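**Retrosynthetic overview**
- Side chain: cut the C4–C5 bond of the dienoic acid (Heck), giving a ring vinyl carbinol and (2Z)-3-iodobut-2-enoic acid; this sets 4E and carries 2Z in.
- Key disconnection: the bond between the ring quaternary carbon and its CH2O carbon. That carbon, already carrying the complete HMG methyl ester, is used with reversed polarity as a nucleophilic acyloxymethyl unit (a hydroxymethyl d1 equivalent) that attacks the β-carbon of a prochiral para-quinol dienone. This desymmetrization sets both ring stereocentres, CH2O anti to a bulky silyloxy group.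
- The para-quinol comes from 2,6-dimethylphenol: oxidative dearomatization to the quinone monoketal, vinyl addition, unmasking, silylation.
- The HMG stereocentre comes from enzymatic desymmetrization of dimethyl 3-hydroxy-3-methylglutarate; its acid arm is extended by a glycolate unit whose CO2H is later lost as CO2.
- Rings: the target's only ring is the carbocycle, inherited from the arene; no ring-forming step is needed (the dioxolane made in step 1 is temporary and removed in step 2).

Assumption: compound 9, pig liver esterase (PLE), 4CzIPN and both enantiomers of trans-2-(9H-carbazol-9-yl)cyclohexan-1-amine are taken as available; PLE is taken to give the (S)-half-ester from 9; if a test run of step 7 shows the opposite sense of induction, the (1S,2S)-amine replaces the (1R,2R)-amine.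

**Step 1**
Reactants: 1 2,6-dimethylphenol; 2 ethane-1,2-diol (ethylene glycol)
Product: 4 7,9-dimethyl-1,4-dioxaspiro[4.5]deca-6,9-dien-8-one, via 4-(2-hydroxyethoxy)-2,6-dimethylphenol 3 (not isolated)
Conditions: PhI(OAc)2 (2.2 equiv), ethylene glycol/CH2Cl2, 0 °C → rt
Reagents that add atoms: none
Why: Hypervalent-iodine oxidative dearomatization in two successive two-electron oxidations (para C–O bond formation, then spiroketalization by the pendant hydroxyl) gives the para-quinone monoketal in which only the carbonyl flanked by the two methyl-bearing carbons is free.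

**Step 2**
Reactants: 4 7,9-dimethyl-1,4-dioxaspiro[4.5]deca-6,9-dien-8-one; 5 vinylmagnesium bromide (CH2=CHMgBr)
Product: 7 4-ethenyl-4-hydroxy-3,5-dimethylcyclohexa-2,5-dien-1-one, via 8-ethenyl-7,9-dimethyl-1,4-dioxaspiro[4.5]deca-6,9-dien-8-ol 6 (not isolated)
Conditions: CeCl3 (1.5 equiv), THF, −78 °C; then 1 M HCl, THF, 0 °C, 30 min
Reagents that add atoms: water, O
Why: Organocerium 1,2-addition to the hindered cross-conjugated ketone followed by acid-catalysed ketal hydrolysis gives the achiral, prochiral para-quinol (no stereocentre yet).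

**Step 3**
Reactants: 7 4-ethenyl-4-hydroxy-3,5-dimethylcyclohexa-2,5-dien-1-one
Product: 8 4-ethenyl-3,5-dimethyl-4-(triethylsilyloxy)cyclohexa-2,5-dien-1-one
Conditions: Et3SiOSO2CF3 (1.3 equiv), 2,6-lutidine, CH2Cl2, −78 → 0 °C
Reagents that add atoms: triethylsilyl trifluoromethanesulfonate, CC[Si](CC)(CC)OS(=O)(=O)C(F)(F)F
Why: Silyl triflate silylation of the hindered tertiary alcohol installs a bulky OSiEt3 group that later shields one face of both enone arms, while the small vinyl group leaves the other face open.

**Step 4**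
Reactants: 9 dimethyl 3-hydroxy-3-methylpentanedioate
Product: 10 (3S)-3-hydroxy-5-methoxy-3-methyl-5-oxopentanoic acid
Conditions: PLE, 0.1 M phosphate buffer pH 8, 1 M NaOH (pH-stat), 25 °C; then HCl to pH 2
Reagents that add atoms: water, O
Why: Enzymatic desymmetrization (enantiotopic-group-selective ester hydrolysis by pig liver esterase) cleaves one of the two ester arms of the prochiral diester and so sets the HMG stereocentre as the (S)-half-ester.

**Step 5**
Reactants: 10 (3S)-3-hydroxy-5-methoxy-3-methyl-5-oxopentanoic acid; 11 benzyl bromoacetate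
Product: 12 1-[2-(benzyloxy)-2-oxoethyl] 5-methyl (3R)-3-hydroxy-3-methylpentanedioate
Conditions: KHCO3 (1.1 equiv), DMF, 25 °C
Reagents that add atoms: none
Why: SN2 O-alkylation of the carboxylate leaves the tertiary alcohol and methyl ester untouched, and the stereocentre is unchanged in space (the descriptor becomes R only because the CIP priorities of the two arms swap).

**Step 6**
Reactants: 12 1-[2-(benzyloxy)-2-oxoethyl] 5-methyl (3R)-3-hydroxy-3-methylpentanedioate
Product: 13 {[(3R)-3-hydroxy-5-methoxy-3-methyl-5-oxopentanoyl]oxy}acetic acid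
Conditions: H2 (1 atm), 10% Pd/C, EtOAc, 25 °C
Reagents that add atoms: none
Why: Catalytic hydrogenolysis removes only the benzyl ester and frees the acyloxyacetic acid that serves as the precursor of the acyloxymethyl unit.

**Step 7** (key step)
Reactants: 8 4-ethenyl-3,5-dimethyl-4-(triethylsilyloxy)cyclohexa-2,5-dien-1-one; 13 {[(3R)-3-hydroxy-5-methoxy-3-methyl-5-oxopentanoyl]oxy}acetic acid (1.5 equiv)
Product: 15 1-{[(1S,2R)-2-ethenyl-2-hydroxy-1,3-dimethyl-5-oxocyclohex-3-en-1-yl]methyl} 5-methyl (3R)-3-hydroxy-3-methylpentanedioate, via silyl ether adduct 14 (not isolated)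
Conditions: (1R,2R)-2-(9H-carbazol-9-yl)cyclohexan-1-amine (20 mol%), 4CzIPN (2 mol%), MeCN, blue LEDs (450 nm), 25 °C, degassed; then 48% aq HF, 0 °C → rt
Reagents that add atoms: none
Why: Proposed new method: photoredox oxidation of the carboxylate of 13 releases CO2 and the nucleophilic acyloxymethyl radical (a one-electron hydroxymethyl d1 equivalent, so that a normally electrophilic oxygenated carbon is joined to the normally electrophilic enone β-carbon), which adds in a desymmetrizing Giese-type conjugate addition to the β-carbon of the chiral iminium ion formed from dienone 8, the primary amine and excess 13 as acid co-catalyst; the catalyst selects one enantiotopic face and the OSiEt3 group blocks that face on one arm, so bond formation occurs on a single arm anti to OSiEt3 (syn to vinyl) and sets the carbinol carbon (R) and the quaternary carbon (S) together; electron transfer from the carbazole, back-reduction by reduced 4CzIPN and hydrolysis give 14, and aqueous HF cleaves the silyl ether; the closest known reaction types are enantioselective iminium-ion trapping of photogenerated nucleophilic radicals at β-substituted cyclic enones to form quaternary centres and photoredox decarboxylative Giese addition.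

**Step 8**
Reactants: 16 but-2-ynoic acid
Product: 17 (2Z)-3-iodobut-2-enoic acid
Conditions: NaI (1.6 equiv), AcOH, 115 °C
Reagents that add atoms: sodium iodide, [Na+].[I-]
Why: Hydroiodination of the ynoic acid (conjugate addition of iodide, then anti protonation) gives the Z-iodoalkene selectively.

**Step 9**
Reactants: 15 1-{[(1S,2R)-2-ethenyl-2-hydroxy-1,3-dimethyl-5-oxocyclohex-3-en-1-yl]methyl} 5-methyl (3R)-3-hydroxy-3-methylpentanedioate; 17 (2Z)-3-iodobut-2-enoic acid (1.5 equiv)
Product: 18 (2Z,4E)-5-[(1R,6S)-1-hydroxy-6-({[(3R)-3-hydroxy-5-methoxy-3-methyl-5-oxopentanoyl]oxy}methyl)-2,6-dimethyl-4-oxocyclohex-2-en-1-yl]-3-methylpenta-2,4-dienoic acid (target)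
Conditions: Pd(OAc)2 (10 mol%), Ag2CO3 (1.5 equiv), DMF, 50 °C, dark; acidify to pH 3
Reagents that add atoms: none
Why: Mizoroki–Heck reaction under ligand-free silver carbonate conditions: the Z-iodoalkene geometry is retained, the terminal CH2 of the vinyl group inserts, and β-hydride elimination can only give the E-alkene because the carbinol carbon bears no hydrogen, so the (2Z,4E)-dienoic acid forms without touching any stereocentre.

**Compound list**
1 | 2,6-dimethylphenol | Cc1cccc(C)c1O | starting material
2 | ethane-1,2-diol (ethylene glycol) | OCCO | starting material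
3 | 4-(2-hydroxyethoxy)-2,6-dimethylphenol | Cc1cc(OCCO)cc(C)c1O | intermediate
4 | 7,9-dimethyl-1,4-dioxaspiro[4.5]deca-6,9-dien-8-one | CC1=CC2(OCCO2)C=C(C)C1=O | intermediate
5 | vinylmagnesium bromide (CH2=CHMgBr) | C=C[Mg]Br | starting material
6 | 8-ethenyl-7,9-dimethyl-1,4-dioxaspiro[4.5]deca-6,9-dien-8-ol | CC1=CC2(OCCO2)C=C(C)C1(O)C=C | intermediate
7 | 4-ethenyl-4-hydroxy-3,5-dimethylcyclohexa-2,5-dien-1-one (achiral) | CC1=CC(=O)C=C(C)C1(O)C=C | intermediate
8 | 4-ethenyl-3,5-dimethyl-4-(triethylsilyloxy)cyclohexa-2,5-dien-1-one (achiral) | CC1=CC(=O)C=C(C)C1(O[Si](CC)(CC)CC)C=C | intermediate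
9 | dimethyl 3-hydroxy-3-methylpentanedioate | COC(=O)CC(C)(O)CC(=O)OC | starting material
10 | (3S)-3-hydroxy-5-methoxy-3-methyl-5-oxopentanoic acid | COC(=O)C[C@@](C)(O)CC(=O)O | intermediate
11 | benzyl bromoacetate | BrCC(=O)OCc1ccccc1 | starting material
12 | 1-[2-(benzyloxy)-2-oxoethyl] 5-methyl (3R)-3-hydroxy-3-methylpentanedioate | COC(=O)C[C@@](C)(O)CC(=O)OCC(=O)OCc1ccccc1 | intermediate
13 | {[(3R)-3-hydroxy-5-methoxy-3-methyl-5-oxopentanoyl]oxy}acetic acid | COC(=O)C[C@@](C)(O)CC(=O)OCC(=O)O | intermediate
14 | 1-{[(1S,2R)-2-ethenyl-1,3-dimethyl-5-oxo-2-(triethylsilyloxy)cyclohex-3-en-1-yl]methyl} 5-methyl (3R)-3-hydroxy-3-methylpentanedioate (CH2O trans to OSiEt3, cis to vinyl) | COC(=O)C[C@@](C)(O)CC(=O)OC[C@]1(C)CC(=O)C=C(C)[C@]1(O[Si](CC)(CC)CC)C=C | intermediate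
15 | 1-{[(1S,2R)-2-ethenyl-2-hydroxy-1,3-dimethyl-5-oxocyclohex-3-en-1-yl]methyl} 5-methyl (3R)-3-hydroxy-3-methylpentanedioate (CH2O trans to OH, cis to vinyl) | COC(=O)C[C@@](C)(O)CC(=O)OC[C@]1(C)CC(=O)C=C(C)[C@]1(O)C=C | intermediate
16 | but-2-ynoic acid | CC#CC(=O)O | starting material
17 | (2Z)-3-iodobut-2-enoic acid | C/C(I)=C/C(=O)O | intermediate
18 | (2Z,4E)-5-[(1R,6S)-1-hydroxy-6-({[(3R)-3-hydroxy-5-methoxy-3-methyl-5-oxopentanoyl]oxy}methyl)-2,6-dimethyl-4-oxocyclohex-2-en-1-yl]-3-methylpenta-2,4-dienoic acid | COC(=O)C[C@@](C)(O)CC(=O)OC[C@]1(C)CC(=O)C=C(C)[C@]1(O)/C=C/C(C)=C\C(=O)O | target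

**Totals**
Total step count: 9. Longest linear sequence: 5 steps (1 → 4 → 7 → 8 → 15 → 18 through steps 1, 2, 3, 7, 9; the HMG branch 9 → 10 → 12 → 13 → 15 → 18 through steps 4, 5, 6, 7, 9 is equally long).

**Three steps most likely to fail**

Step 7 is the main risk.
- Failure modes: the iminium ion of the hindered cross-conjugated dienone may form too slowly, so racemic background addition to free 8 competes; shielding by OSiEt3 may not give a useful anti:syn ratio; a second addition to the remaining enone arm may occur.
- Because the HMG centre is fixed, every other ring stereoisomer is a diastereomer of 15 and can be removed by chromatography.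
- Fallback, setting out from 8 (with 10) and coming back at 14: the same ring–CH2O bond is made with a two-electron hydroxymethyl-anion reagent. (Isopropoxydimethylsilyl)methylmagnesium chloride F1 is made from commercial (chloromethyl)isopropoxydimethylsilane and Mg in THF. It is added to 8 under Cu(OTf)2 (5 mol%) with a chiral imidazolinium-derived N-heterocyclic carbene ligand in Et2O at −30 °C, again anti to OSiEt3, to give (4R,5R)-4-ethenyl-5-{[dimethyl(propan-2-yloxy)silyl]methyl}-3,5-dimethyl-4-(triethylsilyloxy)cyclohex-2-en-1-one F2. Tamao–Fleming oxidation (KF, KHCO3, 30% H2O2, THF/MeOH, 25 °C) gives (4R,5S)-4-ethenyl-5-(hydroxymethyl)-3,5-dimethyl-4-(triethylsilyloxy)cyclohex-2-en-1-one F3. F3 is esterified at once with 10 (EDC·HCl, DMAP, CH2Cl2, 0 °C), because the free hydroxymethyl enone can close onto the enone, to give 14. 14 is then desilylated with aqueous HF as in the second stage of step 7. This costs two extra steps.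

Step 9 is the second risk.
- Failure modes: the vinyl group sits on a carbon flanked by a quaternary centre; the Z-iodoalkene may isomerize; the Z-dienoic acid may lactonize on palladium.
- Fallback, setting out from 15 and coming back at 18: cross-metathesis of 15 with vinylboronic acid pinacol ester (second-generation Hoveyda–Grubbs catalyst, 5 mol%, CH2Cl2, 40 °C) gives 1-({(1S,2R)-2-hydroxy-1,3-dimethyl-5-oxo-2-[(E)-2-(4,4,5,5-tetramethyl-1,3,2-dioxaborolan-2-yl)ethenyl]cyclohex-3-en-1-yl}methyl) 5-methyl (3R)-3-hydroxy-3-methylpentanedioate F4. Stereoretentive Suzuki–Miyaura coupling of F4 with 17 (Pd(PPh3)4, K3PO4, THF/H2O, 50 °C) then gives 18. This costs one extra step.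

Step 2 is the third risk.
- Failure mode: under acid, carbinol ketal 6 can lose its tris-allylic hydroxyl and aromatize to an aryl glycol ether instead of hydrolysing to 7.
- Fallback, setting out from 4 and coming back at 8: the free para-quinol is never made. After the organocerium addition of 5 to 4, the alkoxide is silylated in the same flask (Et3SiOSO2CF3, 2,6-lutidine, −78 → 0 °C) to give 8-ethenyl-7,9-dimethyl-8-(triethylsilyloxy)-1,4-dioxaspiro[4.5]deca-6,9-diene F5. The dioxolane is then removed under buffered conditions (pyridinium p-toluenesulfonate, acetone/H2O, 25 °C) to give 8 directly, replacing steps 2 and 3 with no change in step count.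

**Further compounds**
F1 | step 7 | (isopropoxydimethylsilyl)methylmagnesium chloride | CC(C)O[Si](C)(C)C[Mg]Cl
F2 | step 7 | (4R,5R)-4-ethenyl-5-{[dimethyl(propan-2-yloxy)silyl]methyl}-3,5-dimethyl-4-(triethylsilyloxy)cyclohex-2-en-1-one | CC(C)O[Si](C)(C)C[C@]1(C)CC(=O)C=C(C)[C@]1(O[Si](CC)(CC)CC)C=C
F3 | step 7 | (4R,5S)-4-ethenyl-5-(hydroxymethyl)-3,5-dimethyl-4-(triethylsilyloxy)cyclohex-2-en-1-one | OC[C@]1(C)CC(=O)C=C(C)[C@]1(O[Si](CC)(CC)CC)C=C
F4 | step 9 | 1-({(1S,2R)-2-hydroxy-1,3-dimethyl-5-oxo-2-[(E)-2-(4,4,5,5-tetramethyl-1,3,2-dioxaborolan-2-yl)ethenyl]cyclohex-3-en-1-yl}methyl) 5-methyl (3R)-3-hydroxy-3-methylpentanedioate | COC(=O)C[C@@](C)(O)CC(=O)OC[C@]1(C)CC(=O)C=C(C)[C@]1(O)/C=C/B2OC(C)(C)C(C)(C)O2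
F5 | step 2 | 8-ethenyl-7,9-dimethyl-8-(triethylsilyloxy)-1,4-dioxaspiro[4.5]deca-6,9-diene | CC1=CC2(OCCO2)C=C(C)C1(O[Si](CC)(CC)CC)C=C
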